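## Structural features

The target is a 9-hydroxyphenalen-1-one (enone ring A, central arene ring B, phenol ring C) whose ring B carries across C-5/C-6 a five-membered carbocycle (ring D). Ring D is cis-fused to a cyclopent-2-enone (ring E), and its carbon bound to C-6 is the spiro ketal carbon of a naphtho[1,8-de][1,3]dioxine (ring F on a naphthalene). The two stereocentres are neighbours: the ring D/E fusion CH (S), which lies between the ketal carbon and the ring E carbonyl, and the fusion carbinol carbon (R), which is tertiary, benzylic (on C-5), allylic and γ to the ring E carbonyl. Fragile points are the β-hydroxy ketone (retro-aldol would give an achiral ene-dione and so racemise), the ketal β to the same ketone (base can expel a naphtholate from the enolate), the tautomeric vinylogous acid of rings A/C (its ethers are vinylogous esters, and alkylating an unsymmetrical hydroxyphenalenone gives two regioisomers) and the easily reduced, oxygen-sensitising phenalenone chromophore. The real difficulty is the crowded ketal carbon next to two adjacent stereocentres in a molecule whose spiro ketal is locally mirror-symmetric, so nothing in the skeleton distinguishes the two faces of ring D. The key step uses the fact that ring E is joined to ring D only through the carbinol carbon and the adjacent CH: its other three carbons (C=O, CH=, =CH) can be laid across a ring D alkene as carbon monoxide and a two-carbon alkyne, and the carbinol oxygen can be added afterwards to the benzylic C–H that this creates.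

## Logic of the disconnections

22 from 21. Only the O–CH3 bond at C-9 is cut. The vinylogous acid stays masked from the first step to the last because it would bind cobalt and because an unsymmetrical hydroxyphenalenone cannot be alkylated on one oxygen selectively; bringing the methyl group in with the naphthalene fixes its position. The demand is a dealkylation that is neither basic nor reducing.

21 from 19 through 20. The C–O bond at the benzylic ring-fusion carbon is cut. That carbon then carries a hydrogen, which is what cycloaddition to a CH=CH alkene provides, and this C–H is the weakest in 19. The carbinol then need not survive the metal chemistry; the demand is an oxygenation with overall retention and without base, since base would open the aldol and the ketal.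

19 from 18. A C–Si bond is added at the enone α-carbon. Silicon makes the alkyne a handled liquid, gives an isolable single-diastereomer cobalt complex and fixes the orientation of the alkyne. The price is one protodesilylation.

18 from 14 and 17. Three C–C bonds of ring E are cut: ring-fusion CH to carbonyl, carbonyl to the silyl-bearing carbon, and benzylic ring-fusion CH to the =CH carbon. This removes ring E and both stereocentres at once and leaves 14, which is flat and achiral. The forward step must find one face of a mirror-symmetric alkene and one of two orientations across it; the first is asked of the chiral cluster in 17, the second of the steric difference between the spiro-flanked and the benzylic alkene carbon.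

17 from 15 through 16. The alkyne–cobalt and ligand–cobalt bonds are cut, leaving 15, Co2(CO)8 and a sulfinamide-derived P,S ligand. Preforming and purifying the complex puts the asymmetry into a characterised reagent.

14 from 13. A formyl group is added to the ring D alkene carbon next to the spiro centre; this C–CHO bond is the one broken in the forward decarbonylation. The formyl group is the price of closing ring D by condensation, and one stage earlier it made the alkyne an acceptor. Its removal must not touch the ring A enone, which rules out ester reduction and elimination and points to rhodium-catalysed decarbonylation.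

13 from 11 and 1 through 12. The two ketal C–O bonds and the ring D C=C bond are cut. The ketal carbon is at the ketone oxidation level and bears the arene, so it is the β-carbon of an aryl ynal, to which 1 can add twice; the CH2–CHO arm so created is placed to condense with an ortho formyl group. Ring D, ring F and the quaternary centre form in one operation, with no hydride reagent and no acid ketalisation of a hindered aryl ketone. The demand is that the second, crowded C–O bond forms and that the naphtholate leaves the phenalenone methyl ether alone, hence catalytic carbonate only.

11 from 8 and 9 through 10. The ynal is taken back to the propargylic alcohol and the aryl–alkyne bond is cut. This leaves an ortho bromo aldehyde and a three-carbon alkyne; the coupling needs a tertiary amine base only.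

8 from 6 through 7. Aromatic ring B is taken back to a ring with one CH2 (7, with the ring A carbonyl masked as an aryl benzoate), then the C–Br and C–CHO bonds are cut to reveal a ketone with one α-CH2 (6). An ortho bromo aldehyde is the signature of haloformylation of a ketone, and this ketone has a single enolisable side, so the positions of bromine and formyl group, and with them of the spiro carbon and ring D, are fixed. The forward oxidation must shed the benzoyl group and keep the methyl group.

6 from 3 and 4 through 5. The two bonds from the three-carbon bridge to the naphthalene are cut (acyl–arene and alkyl–arene). Ring B is thus a propanoyl unit across the free peri positions of a 1,8-dioxygenated naphthalene. The two oxygens must differ: acylation then goes para to the methoxy group, which puts the methyl ether on ring C on the side of the future spiro carbon, as 14 requires.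

3 from 1 through 2. The ester and ether bonds are cut. 1 therefore serves twice, as the source of rings A–C and as the ketal diol.

## Other disconnections considered

Alternative 1: The cut is in ring B, at the C3a–C4 and C5–C6 bonds, which turns the arene into a furan diene plus a vinyl group and opens ring D at the same time.
- Forward step: acid would dehydrate lactol A2 to isobenzofuran A3; its furan carbons add intramolecularly to the vinyl group on the carbinol carbon, and loss of the oxygen bridge as water aromatises ring B to give A1, the 2,3-dihydro-1H-phenalene analogue of 21.
- In its favour: the carbinol oxygen and both stereocentres are in place beforehand on a monocyclic 4-hydroxycyclopentenone that can be made enantiopure by known means. On absolute stereocontrol and on precedent for the reaction type this plan is the better of the two.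
- Against it here: acid acts twice on a substrate holding a tertiary allylic carbinol β to a ketone and the aryl ketal; the dienophile is an unactivated vinyl group on a fully substituted carbon; A2 needs the ketal built on a ketone flanked by the substituted cyclopentenone CH; A1 still has a saturated ring A, so a benzylic oxidation at one of two CH2 groups and a dehydrogenation come late on the complete molecule.
- Comparison: structurally it builds the arene and keeps ring E, where the chosen plan keeps the arene and builds ring E. Mechanistically it is pericyclic and intramolecular, hence surer in regiochemistry. In step economy it is worse: redox steps on ring A add to the demethylation and the substrate is longer to make.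

Alternative 2: The cut takes the bond between the ring-fusion CH and the ring E carbon that becomes the carbonyl, together with one ketal C–O bond, so rings E and F close together.
- Forward step: BF3·OEt2 buffered with 2,6-di-tert-butylpyridine would activate the Z-enal of A5; the enol ether carbon of ring D attacks the aldehyde and the pendant naphthol captures the oxocarbenium ion, giving spiroketal cyclopentenol A4.
- In its favour: the carbinol stereocentre exists beforehand as a silyl ether and can come from a known enantioselective addition to a ketone; it then dictates the CH centre through the obligatory cis fusion. On absolute control this is better than the chosen plan.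
- Against it: the Z-enal can isomerise under the Lewis acid to the E isomer, which cannot reach; the tertiary benzylic, allylic silyl ether can ionise; the enol ether with a free peri naphthol is labile and lengthy to assemble.
- Comparison: both plans form ring E last, this one from a ring D that already carries the carbinol. A cationic cascade stands against a metal-mediated cycloaddition, each without close precedent on such a substrate, so they are equals there. A4 needs oxidation of the allylic alcohol, desilylation and demethylation, which equals the three closing steps of the chosen plan, but the substrate needs more steps than 14.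

Alternative 3: The cut takes both ketal C–O bonds and the bond between the ring-fusion CH and the carbinol carbon, so rings F and D close in one operation from 1 and ynone A7.
- Forward step: base would add 1 twice to the ynone β-carbon and the resulting enolate adds to the ortho aryl ketone, giving spiroketal indanol A6 with cis acetyl and dimethoxymethyl groups; acetal hydrolysis and aldol condensation of the acetyl methyl onto the aldehyde would then close ring E.
- In its favour: it is the most convergent plan; it uses the same double oxa-Michael logic as step 8 of the chosen plan (equal on that point), installs the carbinol oxygen directly and closes ring E without stoichiometric metal. In step economy it is the better plan.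
- Against it: both stereocentres arise in a reversible base-mediated aldol addition with nothing to control absolute configuration; the aryl ketone next to the acetal is hindered; the later condensation puts base or acid on a tertiary β-hydroxy ketone prone to retro-aldol.
- Comparison: it forms rings D and F where the chosen plan forms ring E. Every step is of a known polar type, an advantage over the cobalt step. On absolute stereocontrol it is no better than the chosen plan, whose chiral cobalt complex at least offers a defined source of asymmetry.

Key step: step 11

Remark: which antipode of the P,S ligand leads to the (S,R) adduct cannot be derived for this alkene from the norbornadiene cases; it is assigned by a test reaction.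
Remark: the ligand, N-benzyl-N-(diphenylphosphanyl)-2-methylpropane-2-sulfinamide, is a known compound two steps from commercial 2-methylpropane-2-sulfinamide and is used as a reagent.

## Route

Step 1
Reactants: 1 naphthalene-1,8-diol
Product: 2 8-methoxynaphthalen-1-ol
Conditions: MeI (1.1 equiv), K2CO3 (1.1 equiv), acetone, reflux
Reagents that add atoms: iodomethane, CI
Why: Williamson ether synthesis; the strong O–H···O hydrogen bond in the monoanion and in the monoether lowers the acidity and nucleophilicity of the second hydroxyl, so monoalkylation should be selective.

Step 2
Reactants: 2 8-methoxynaphthalen-1-ol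
Product: 3 8-methoxynaphthalen-1-yl benzoate
Conditions: BzCl (1.2 equiv), Et3N (1.5 equiv), DMAP (5 mol %), CH2Cl2, 0 °C → rt
Reagents that add atoms: benzoyl chloride, O=C(Cl)c1ccccc1
Why: DMAP-catalysed esterification of the hindered, hydrogen-bonded naphthol; the benzoate deactivates its ring so that the two halves of the naphthalene differ electronically in step 3, and it later leaves from oxygen in step 5.

Step 3
Reactants: 3 8-methoxynaphthalen-1-yl benzoate; 4 3-chloropropanoyl chloride
Product: 6 ring B ketone (7-methoxy-1-oxo-2,3-dihydro-1H-phenalen-6-yl benzoate), via chloropropanoyl ketone 5 (not isolated)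
Conditions: 4 (1.2 equiv), AlCl3 (2.5 equiv), CH2Cl2, 0 °C → rt; then 40 °C
Reagents that add atoms: none
Why: Friedel–Crafts acylation para to the methoxy group (the most activated position) followed by intramolecular Friedel–Crafts cycloalkylation of the β-chloro ketone, through its AlCl3-bound enone, at the peri position para to the benzoyloxy group, the only site in reach; this order fixes the methoxy group para to the ketone-bearing carbon.

Step 4
Reactants: 6 ring B ketone
Product: 7 3-bromo-2-formyl-6-methoxy-1H-phenalen-7-yl benzoate
Conditions: PBr3 (3 equiv), DMF (6 equiv), CHCl3, 0 → 60 °C; then aq. NaOAc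
Reagents that add atoms: phosphorus tribromide, BrP(Br)Br; N,N-dimethylformamide, CN(C)C=O; water, O
Why: Vilsmeier–Haack–Arnold haloformylation as for 1-tetralones: the enolisable aryl ketone is C-formylated by the bromoiminium salt and its oxygen replaced by bromide; the single α-CH2 leaves no regiochemical choice.

Step 5
Reactants: 7 3-bromo-2-formyl-6-methoxy-1H-phenalen-7-yl benzoate
Product: 8 6-bromo-9-methoxy-1-oxo-1H-phenalene-5-carbaldehyde
Conditions: DDQ (1.2 equiv), 1,4-dioxane/H2O (20:1), rt
Reagents that add atoms: none
Why: DDQ dehydrogenation: hydride abstraction from the benzylic, allylic CH2 gives a phenalenylium-type cation that is an O-acylated phenalenone, and acyl transfer to water releases the neutral ketone; this is the reaction type of DDQ oxidation of enol esters to enones and of Vilsmeier-derived dihydronaphthalenes to naphthaldehydes, and the acyl group should leave far faster than the methyl group.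

Step 6
Reactants: 8 6-bromo-9-methoxy-1-oxo-1H-phenalene-5-carbaldehyde; 9 prop-2-yn-1-ol
Product: 10 6-(3-hydroxyprop-1-yn-1-yl)-9-methoxy-1-oxo-1H-phenalene-5-carbaldehyde
Conditions: 9 (1.5 equiv), PdCl2(PPh3)2 (3 mol %), CuI (5 mol %), Et3N, THF, 50 °C
Reagents that add atoms: none
Why: Sonogashira coupling; the bromide is activated by the ortho formyl group and the electron-poor tricycle, and a tertiary amine is used because secondary amines could displace the vinylogous ester methoxy group.

Step 7
Reactants: 10 6-(3-hydroxyprop-1-yn-1-yl)-9-methoxy-1-oxo-1H-phenalene-5-carbaldehyde
Product: 11 3-(5-formyl-9-methoxy-1-oxo-1H-phenalen-6-yl)prop-2-ynal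
Conditions: Dess–Martin periodinane (1.2 equiv), CH2Cl2, 0 °C → rt
Reagents that add atoms: none
Why: Dess–Martin oxidation of a propargylic alcohol to the ynal under neutral conditions; no other oxidisable group is present.

Step 8
Reactants: 11 3-(5-formyl-9-methoxy-1-oxo-1H-phenalen-6-yl)prop-2-ynal; 1 naphthalene-1,8-diol
Product: 13 spiro-indene-2-carbaldehyde (ring D closed; CHO on the alkene carbon next to the spiro carbon), via ketal dialdehyde 12 (not isolated)
Conditions: 1 (1.05 equiv), K2CO3 (0.3 equiv), 4 Å MS, MeCN, 0 °C → rt; then 50 °C
Reagents that add atoms: none
Why: Base-catalysed double oxa-Michael addition of the naphthalenediol to the ynal β-carbon (known for activated alkynes with catechols and 1,8-naphthalenediols) gives the ketal with a CH2–CHO arm, whose intramolecular aldol condensation (5-exo) onto the ortho formyl group closes ring D; dehydration removes the acidic α-hydrogen and so locks the ketal against retro-Michael opening.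

Step 9
Reactants: 13 spiro-indene-2-carbaldehyde
Product: 14 spiro-indene ketal (9-methoxyphenalen-1-one with ring D alkene CH=CH between the spiro ketal carbon on C-6 and C-5)
Conditions: RhCl3·3H2O (5 mol %), dppp (10 mol %), diglyme, 160 °C, Ar
Reagents that add atoms: none
Why: Rhodium-catalysed Tsuji–Wilkinson-type decarbonylation of an α,β-unsaturated aldehyde (oxidative addition into the formyl C–H, CO extrusion, C–H reductive elimination with retention of the alkene); the alkene has no allylic hydrogen to isomerise.

Step 10
Reactants: 15 ethynyltrimethylsilane
Product: 17 Co2(CO)4(μ-HC≡CSiMe3)[μ-t-BuS(O)N(Bn)PPh2-κP:κS] as one diastereomer, via hexacarbonyl alkyne complex 16 (not isolated)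
Conditions: Co2(CO)8 (1.0 equiv), hexane, rt; then P,S ligand (1.0 equiv; enantiomer chosen to give the (S,R) adduct 18 in step 11), toluene, 65 °C; crystallisation
Reagents that add atoms: dicobalt octacarbonyl, [Co].[Co].[C-]#[O+].[C-]#[O+].[C-]#[O+].[C-]#[O+].[C-]#[O+].[C-]#[O+].[C-]#[O+].[C-]#[O+]; N-benzyl-N-(diphenylphosphanyl)-2-methylpropane-2-sulfinamide, CC(C)(C)S(=O)N(Cc1ccccc1)P(c1ccccc1)c1ccccc1
Why: Complexation of a terminal alkyne with Co2(CO)8 and thermal replacement of two further CO by a bridging P,S ligand are both standard; the sulfur stereocentre makes the two cluster configurations diastereomers, and the major one should be obtained pure by crystallisation.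

Step 11
Reactants: 14 spiro-indene ketal; 17 P,S-bridged dicobalt complex of ethynyltrimethylsilane
Product: 18 cis-fused α-trimethylsilyl cyclopentenone (S at the ring-fusion CH next to the spiro carbon; R at the benzylic ring-fusion CH)
Conditions: 17 (2.0 equiv), NMO (6 equiv), CH2Cl2, rt → 40 °C; then air, SiO2
Reagents that add atoms: none
Why: Proposed new method: NMO oxidises a CO ligand of 17 and the hemilabile sulfur arm opens a site on one cobalt, where the ring D alkene of 14 binds and inserts into the Co–C bond of the unsubstituted alkyne carbon (C–C bond to the benzylic alkene carbon); CO then inserts into the remaining Co–C(alkene) bond (C–C bond at the spiro-flanked carbon) and reductive elimination joins the acyl carbon to the silyl-bearing alkyne carbon. The closest known reaction type is the intermolecular Pauson–Khand reaction of P,S-bridged dicobalt complexes of ethynyltrimethylsilane with norbornadiene, together with amine-N-oxide-promoted reactions of alkyne–Co2(CO)6 complexes with cyclopentene-type alkenes; an unstrained indene next to a spiro carbon lies outside both, so the complex is used in excess. Ring E is closed by a metal-mediated [2+2+1] cycloaddition (cobaltacyclopentene formation, migratory CO insertion, reductive elimination), not by cyclisation of a chain. Both stereocentres arise in the suprafacial alkene insertion, which forces the two ring-fusion hydrogens cis; the absolute sense, that is which enantiotopic face of the flat, mirror-symmetric indene is used, is set by the cluster chirality (which cobalt carries phosphorus), itself fixed by the sulfinyl stereocentre of the ligand. The regiochemistry required, carbonyl on the spiro-flanked carbon and =CH on the benzylic carbon, should follow from sterics (the long Co–C bond tolerates the neopentyl-type carbon better than the short C–C bond to the alkyne) and can be reinforced by coordination of a ketal oxygen to cobalt. The silyl group places itself α to the carbonyl and removes the second regiochemical variable. The ring A enone is electron-poor and part of the delocalised tricycle and should not act as the alkene partner.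

Step 12
Reactants: 18 cis-fused α-trimethylsilyl cyclopentenone
Product: 19 cis-fused cyclopent-2-enone (S at the CH next to the spiro carbon; S at the benzylic CH)
Conditions: TBAF (1.2 equiv), AcOH (1.2 equiv), THF, 0 °C → rt, Ar
Reagents that add atoms: none
Why: Fluoride-induced protodesilylation of a 2-silyl enone (attack at silicon, protonation of the vinyl anion by AcOH), known for Pauson–Khand adducts of ethynyltrimethylsilane; the acetic acid buffer keeps the medium from deprotonating the γ- and α′-positions, so both stereocentres are untouched.

Step 13
Reactants: 19 cis-fused cyclopent-2-enone
Product: 21 spiropreussione B 9-O-methyl ether (S at the ring-fusion CH; R at the carbinol carbon), via ring-fusion hydroperoxide 20 (not isolated)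
Conditions: NHPI (20 mol %), AIBN (5 mol %), O2 (1 atm), MeCN, 60 °C, dark; then PPh3 (1.2 equiv), 0 °C
Reagents that add atoms: dioxygen, O=O
Why: N-hydroxyphthalimide-mediated aerobic C–H oxidation (hydrogen-atom transfer, capture of the carbon radical by O2, reduction of the hydroperoxide by PPh3): the ring-fusion C–H is tertiary, benzylic and allylic to the enone and by far the weakest in 19. The planar radical can take up oxygen only on the face that keeps the two five-membered rings cis-fused (the convex face, where the hydrogen was), so the carbinol forms with retention relative to the untouched CH. No base is present, which avoids retro-aldol and ketal β-elimination.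

Step 14
Reactants: 21 spiropreussione B 9-O-methyl ether
Product: 22 spiropreussione B
Conditions: MgI2·OEt2 (3 equiv), toluene/THF, 50 °C; then aq. NH4Cl
Reagents that add atoms: none
Why: Chelation-assisted dealkylation of a methyl ether peri to a carbonyl group: magnesium binds the C-1 carbonyl and the C-9 methoxy oxygen and iodide removes the methyl group by SN2; the neutral conditions should spare the β-hydroxy ketone, the tertiary carbinol and the ketal.

## Compound list

1 | naphthalene-1,8-diol | Oc1cccc2cccc(O)c12 | starting material
2 | 8-methoxynaphthalen-1-ol | COc1cccc2cccc(O)c12 | intermediate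
3 | 8-methoxynaphthalen-1-yl benzoate | COc1cccc2cccc(OC(=O)c3ccccc3)c12 | intermediate
4 | 3-chloropropanoyl chloride | ClCCC(Cl)=O | starting material
5 | 5-(3-chloropropanoyl)-8-methoxynaphthalen-1-yl benzoate | COc1ccc(C(=O)CCCl)c2cccc(OC(=O)c3ccccc3)c12 | intermediate (not isolated)
6 | 7-methoxy-1-oxo-2,3-dihydro-1H-phenalen-6-yl benzoate | COc1ccc2C(=O)CCc3ccc(OC(=O)c4ccccc4)c1c23 | intermediate
7 | 3-bromo-2-formyl-6-methoxy-1H-phenalen-7-yl benzoate | COc1ccc2C(Br)=C(C=O)Cc3ccc(OC(=O)c4ccccc4)c1c23 | intermediate
8 | 6-bromo-9-methoxy-1-oxo-1H-phenalene-5-carbaldehyde | O=C1C=Cc2cc(C=O)c(Br)c3ccc(OC)c1c23 | intermediate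
9 | prop-2-yn-1-ol | C#CCO | starting material
10 | 6-(3-hydroxyprop-1-yn-1-yl)-9-methoxy-1-oxo-1H-phenalene-5-carbaldehyde | O=C1C=Cc2cc(C=O)c(C#CCO)c3ccc(OC)c1c23 | intermediate
11 | 3-(5-formyl-9-methoxy-1-oxo-1H-phenalen-6-yl)prop-2-ynal | O=C1C=Cc2cc(C=O)c(C#CC=O)c3ccc(OC)c1c23 | intermediate
12 | ketal dialdehyde: 9-methoxy-1-oxo-6-[2-(2-oxoethyl)naphtho[1,8-de][1,3]dioxin-2-yl]-1H-phenalene-5-carbaldehyde | O=C1C=Cc2cc(C=O)c(c4ccc(OC)c1c24)C1(Oc2cccc4cccc(c24)O1)CC=O | intermediate (not isolated)
13 | spiro-indene-2-carbaldehyde: 9-methoxyphenalen-1-one fused at C-5/C-6 to an indene-type ring D, spiro ketal carbon (C-2 of naphtho[1,8-de][1,3]dioxine) on C-6, CHO on the neighbouring alkene carbon | O=C1C=Cc2cc3c(c4ccc(OC)c1c24)C1(Oc2cccc4cccc(c24)O1)C(C=O)=C3 | intermediate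
14 | spiro-indene ketal: as 13 with H in place of CHO (ring D alkene CH=CH) | O=C1C=Cc2cc3c(c4ccc(OC)c1c24)C1(Oc2cccc4cccc(c24)O1)C=C3 | intermediate (key-step precursor)
15 | ethynyltrimethylsilane | C#C[Si](C)(C)C | starting material
16 | Co2(CO)6(μ-HC≡CSiMe3), written as its components | C[Si](C)(C)C#C.[Co].[Co].[C-]#[O+].[C-]#[O+].[C-]#[O+].[C-]#[O+].[C-]#[O+].[C-]#[O+] | intermediate (not isolated)
17 | Co2(CO)4(μ-HC≡CSiMe3)[μ-t-BuS(O)N(Bn)PPh2-κP:κS], one diastereomer, written as its components (sulfur stereocentre of the enantiopure ligand left unspecified in the SMILES here and in step 10) | C[Si](C)(C)C#C.CC(C)(C)S(=O)N(Cc1ccccc1)P(c1ccccc1)c1ccccc1.[Co].[Co].[C-]#[O+].[C-]#[O+].[C-]#[O+].[C-]#[O+] | intermediate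
18 | cis-fused 2-(trimethylsilyl)cyclopent-2-enone on ring D of 14; S at the CH next to the spiro carbon, R at the benzylic CH | O=C1C=Cc2cc3c(c4ccc(OC)c1c24)C1(Oc2cccc4cccc(c24)O1)[C@@H]1C(=O)C([Si](C)(C)C)=C[C@H]31 | intermediate (key-step product)
19 | cis-fused cyclopent-2-enone; S at the CH next to the spiro carbon, S at the benzylic CH | O=C1C=Cc2cc3c(c4ccc(OC)c1c24)C1(Oc2cccc4cccc(c24)O1)[C@@H]1C(=O)C=C[C@H]31 | intermediate
20 | hydroperoxide at the benzylic ring-fusion carbon; S at the CH, R at the C–OOH | O=C1C=Cc2cc3c(c4ccc(OC)c1c24)C1(Oc2cccc4cccc(c24)O1)[C@@H]1C(=O)C=C[C@]31OO | intermediate (not isolated)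
21 | spiropreussione B 9-O-methyl ether; S at the CH, R at the carbinol | O=C1C=Cc2cc3c(c4ccc(OC)c1c24)C1(Oc2cccc4cccc(c24)O1)[C@@H]1C(=O)C=C[C@]31O | intermediate
22 | spiropreussione B | O=C1C=Cc2cc3c(c4ccc(O)c1c24)C1(Oc2cccc4cccc(c24)O1)[C@@H]1C(=O)C=C[C@]31O | target

## Step count and least certain steps

Total step count: 14. Longest linear sequence: 13 steps (1 to 22 through steps 1–9 and 11–14; step 10 is a one-step side branch).

Step 11 (key step). The cycloaddition may not start, because the unstrained, hindered alkene may fail to enter the coordination sphere before the complex decomposes, or regio- and facial selectivity may leak. Fallback with known chemistry, from 14: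
- [2+2] cycloaddition with dichloroketene (Cl2CHCOCl, Et3N), which places the ketene carbonyl on the non-benzylic carbon of styrene-type alkenes, should give racemic cis-fused dichlorocyclobutanone F1.
- Reductive dechlorination (Zn, NH4Cl, MeOH) gives cyclobutanone F2.
- Ring expansion with diazomethane, with migration of the CH2 carbon, gives cyclopentanone F3.
- The kinetic trimethylsilyl enol ether F4 (LiHMDS, TMSCl, −78 °C; deprotonation at CH2, not at the hindered ring-fusion CH) is dehydrogenated with Pd(OAc)2 (Saegusa oxidation) to racemic 19.
- Preparative chromatography on a chiral stationary phase separates the antipode F5, which is discarded; the route is rejoined at 19.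

Step 13. The intermediate may fragment through alkoxy radicals (β-scission of the strained ring fusion), or oxygen may be taken up at the α-carbon of the delocalised radical. Fallback, from 19, ionic instead of radical: catalytic Cs2CO3 in DMSO under O2 with P(OEt)3 generates the extended dienolate, which takes up O2 at the γ-carbon to give the same hydroperoxide 20 and, after reduction, 21. This makes no new compound; it is held in reserve because base exposes 21 to retro-aldol and ketal β-elimination.

Step 8. The sequence may stall after the first conjugate addition, since the second closure creates a tetrasubstituted carbon next to a peri-substituted arene, or the ynal may polymerise. Fallback, from 11, separating the events and changing how the second C–O bond is made: catalytic DABCO at 0 °C should allow only the first addition, giving β-aryloxy enal F6; catalytic camphorsulfonic acid then protonates the enol ether and the peri hydroxyl captures the oxocarbenium ion to give 12, now isolated; catalytic K2CO3 effects the aldol condensation, rejoining at 13.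

Step 3. Ring closure para to the benzoyloxy group may fail, or AlCl3 may cause loss of the methyl group or migration of the benzoyl group. Fallback, from 2, reversing the order of the two ring-forming bonds:
- Bromination para to the hydroxyl (NBS) gives 4-bromo-8-methoxynaphthalen-1-ol F7; benzoylation gives bromo benzoate F8.
- Heck reaction with acrylic acid (Pd(OAc)2, P(o-tol)3, Et3N) gives cinnamic-type acid F9; hydrogenation (H2, Pd/C) gives propanoic acid F10.
- Friedel–Crafts cycloacylation (trifluoroacetic anhydride) onto the peri position para to the methoxy group rejoins at 6.

Step 5. The cation may lose the wrong oxygen substituent (demethylation instead of debenzoylation), or water may add to ring carbons and lead to over-oxidation. Fallback, from 6: remove the benzoate first (K2CO3, MeOH) to give hydroxy ketone F11, haloformylate (PBr3, DMF; a transient formate is lost on aqueous work-up) to give bromo enal F12, and dehydrogenate it with DDQ, a plain phenol-to-phenalenone oxidation, rejoining at 8.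

## Further compounds

F1 | step 11 | racemic cis-fused dichlorocyclobutanone on ring D of 14 (C=O on the spiro-flanked carbon, CCl2 on the benzylic carbon; one enantiomer drawn) | O=C1C=Cc2cc3c(c4ccc(OC)c1c24)C1(Oc2cccc4cccc(c24)O1)[C@@H]1C(=O)C(Cl)(Cl)[C@H]31
F2 | step 11 | racemic cis-fused cyclobutanone (one enantiomer drawn) | O=C1C=Cc2cc3c(c4ccc(OC)c1c24)C1(Oc2cccc4cccc(c24)O1)[C@@H]1C(=O)C[C@H]31
F3 | step 11 | racemic cis-fused cyclopentanone (one enantiomer drawn) | O=C1C=Cc2cc3c(c4ccc(OC)c1c24)C1(Oc2cccc4cccc(c24)O1)[C@@H]1C(=O)CC[C@H]31
F4 | step 11 | racemic trimethylsilyl enol ether of F3 (one enantiomer drawn) | O=C1C=Cc2cc3c(c4ccc(OC)c1c24)C1(Oc2cccc4cccc(c24)O1)[C@@H]1C(O[Si](C)(C)C)=CC[C@H]31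
F5 | step 11 | enantiomer of 19 | O=C1C=Cc2cc3c(c4ccc(OC)c1c24)C1(Oc2cccc4cccc(c24)O1)[C@H]1C(=O)C=C[C@@H]31
F0 | step 13 | none | none
F6 | step 8 | 6-{1-[(8-hydroxynaphthalen-1-yl)oxy]-3-oxoprop-1-en-1-yl}-9-methoxy-1-oxo-1H-phenalene-5-carbaldehyde (E/Z mixture) | O=C1C=Cc2cc(C=O)c(c3ccc(OC)c1c23)C(Oc1cccc2cccc(O)c12)=CC=O
F7 | step 3 | 4-bromo-8-methoxynaphthalen-1-ol | COc1cccc2c(Br)ccc(O)c12
F8 | step 3 | 4-bromo-8-methoxynaphthalen-1-yl benzoate | COc1cccc2c(Br)ccc(OC(=O)c3ccccc3)c12
F9 | step 3 | (E)-3-[4-(benzoyloxy)-5-methoxynaphthalen-1-yl]prop-2-enoic acid | COc1cccc2c(/C=C/C(O)=O)ccc(OC(=O)c3ccccc3)c12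
F10 | step 3 | 3-[4-(benzoyloxy)-5-methoxynaphthalen-1-yl]propanoic acid | COc1cccc2c(CCC(O)=O)ccc(OC(=O)c3ccccc3)c12
F11 | step 5 | 6-hydroxy-7-methoxy-2,3-dihydro-1H-phenalen-1-one | COc1ccc2C(=O)CCc3ccc(O)c1c23
F12 | step 5 | 3-bromo-7-hydroxy-6-methoxy-1H-phenalene-2-carbaldehyde | COc1ccc2C(Br)=C(C=O)Cc3ccc(O)c1c23
A1 | alternative 1 | 2,3-dihydro-1H-phenalene analogue of spiropreussione B methyl ether | C1CCc2cc3c(c4ccc(OC)c1c24)C1(Oc2cccc4cccc(c24)O1)[C@@H]1C(=O)C=C[C@]31O
A2 | alternative 1 | lactol (hemiketal of the tetralone carbonyl with the benzylic alcohol) carrying the spiro ketal and the 4-hydroxy-4-vinylcyclopentenone | OC12CCCc3c(OC)ccc(c31)C(O2)C1(Oc2cccc4cccc(c24)O1)[C@@H]1C(=O)C=C[C@@]1(C=C)O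
A3 | alternative 1 | isobenzofuran formed from A2 by loss of water | c1(oc2CCCc3c(OC)ccc1c23)C1(Oc2cccc4cccc(c24)O1)[C@@H]1C(=O)C=C[C@@]1(C=C)O
A4 | alternative 2 | spiroketal cyclopentenol with triethylsilyl ether at the ring-fusion carbinol | O=C1C=Cc2cc3c(c4ccc(OC)c1c24)C1(Oc2cccc4cccc(c24)O1)[C@@H]1[C@@H](O)C=C[C@]31O[Si](CC)(CC)CC
A5 | alternative 2 | ring D aryl enol ether with pendant naphthol, Z-enal and triethylsilyl ether | O=C1C=Cc2cc3c(c4ccc(OC)c1c24)C(Oc1cccc2cccc(O)c12)=C[C@@]3(/C=C\C=O)O[Si](CC)(CC)CC
A6 | alternative 3 | spiroketal indanol with cis acetyl and dimethoxymethyl groups | O=C1C=Cc2cc3c(c4ccc(OC)c1c24)C1(Oc2cccc4cccc(c24)O1)[C@H](C(C)=O)[C@]3(O)C(OC)OC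
A7 | alternative 3 | 5-(2,2-dimethoxyacetyl)-9-methoxy-6-(3-oxobut-1-yn-1-yl)-1H-phenalen-1-one | O=C1C=Cc2cc(C(=O)C(OC)OC)c(C#CC(C)=O)c3ccc(OC)c1c23
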